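**Retrosynthetic overview**

- The target is a (3R)-isoflavan with C3 as its only stereocentre. The route rests on ring A being a phloroglucinol nucleus: its three ring CH carbons are equivalent and each is flanked by two hydroxyls, so one carbon can become C4a and a neighbouring oxygen O1, while C4, C3 and C2 of ring C come from a 2-arylacrolein that already carries ring B with its dimethylpyran ring.
- Key disconnection: C4–C4a and O1–C2, made in one operation by amine-catalysed Friedel–Crafts addition, enantioselective enamine protonation (sets C3) and lactol closure.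
- Ring order: the pyran ring of ring B first (propargyl ether Claisen/electrocyclisation on 2,4-dihydroxybenzaldehyde), then ring C as the lactol. The lactol is opened by borohydride and ring C re-closed at O1–C2 by Mitsunobu etherification, so that no acid-generated oxocarbenium ion sits next to C3–H.
- Ring A is finished last: 7-O-silylation, 5-O-(1,1-dimethylallyl) ether, Claisen shift to C6, 5-O-methylation, desilylation.

Key step: step 7

Remark on the chemistry: the facial sense of the enamine protonation is assumed to give (3R) with the (S)-diamine (from L-tert-leucine); if a test run shows (3S), the (R)-diamine is used and nothing else changes.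

Abbreviation used in names: Ar = 2,2-dimethyl-5-[(triisopropylsilyl)oxy]-2H-chromen-8-yl (ring B with its pyran ring, bonded through C8, which is C1′ of the isoflavan).

**Route**

Step 1
Reactants: 1 2,4-dihydroxybenzaldehyde
Product: 2 2-hydroxy-4-[(triisopropylsilyl)oxy]benzaldehyde
Conditions: TIPSCl (1.05 equiv), imidazole, CH2Cl2, 0 °C
Reagents that add atoms: chlorotriisopropylsilane, CC(C)[Si](Cl)(C(C)C)C(C)C
Why: Phenol silylation in which the 2-OH is held in a hydrogen bond to the formyl group, so the bulky chloride should take the free and more acidic 4-OH.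

Step 2
Reactants: 2 2-hydroxy-4-[(triisopropylsilyl)oxy]benzaldehyde; 3 3-chloro-3-methylbut-1-yne
Product: 4 2-[(2-methylbut-3-yn-2-yl)oxy]-4-[(triisopropylsilyl)oxy]benzaldehyde
Conditions: 3 (1.5 equiv), DBU, CuCl2·2H2O (1 mol %), MeCN, 0 °C → rt
Reagents that add atoms: none
Why: Copper-catalysed O-propargylation of a phenol with a tertiary propargylic chloride, which works on electron-poor, hydrogen-bonded phenols and should spare the aryl silyl ether at 0 °C; placing the ether on O2 and not on O4 is what later puts the pyran oxygen on C2′.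

Step 3
Reactants: 4 2-[(2-methylbut-3-yn-2-yl)oxy]-4-[(triisopropylsilyl)oxy]benzaldehyde
Product: 6 2,2-dimethyl-5-[(triisopropylsilyl)oxy]-2H-chromene-8-carbaldehyde, via allenylphenol 5 (not isolated)
Conditions: o-xylene, 140 °C
Reagents that add atoms: none
Why: Aryl propargyl ether Claisen rearrangement followed by 1,5-hydrogen shift and 6π oxa-electrocyclisation; the only free ortho carbon of the ether oxygen is the one between the two oxygens, so the pyran ring can only fuse in the 2′,3′ sense with the silyloxy group at C4′.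

Step 4
Reactants: 6 2,2-dimethyl-5-[(triisopropylsilyl)oxy]-2H-chromene-8-carbaldehyde
Product: 7 8-(2-methoxyethenyl)-2,2-dimethyl-5-[(triisopropylsilyl)oxy]-2H-chromene (E/Z mixture)
Conditions: MeOCH2PPh3Cl, NaN(SiMe3)2, THF, 0 °C; then 6, 0 °C → rt
Reagents that add atoms: (methoxymethyl)triphenylphosphonium chloride, COC[P+](c1ccccc1)(c1ccccc1)c1ccccc1.[Cl-]
Why: Wittig methoxymethylenation of an aryl aldehyde with the preformed ylide; the enol ether geometry is irrelevant because both isomers hydrolyse to the same aldehyde.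

Step 5
Reactants: 7 8-(2-methoxyethenyl)-2,2-dimethyl-5-[(triisopropylsilyl)oxy]-2H-chromene
Product: 8 2-Ar-acetaldehyde
Conditions: 1 M aq. HCl, THF, 40 °C
Reagents that add atoms: water, O
Why: Acid-catalysed enol ether hydrolysis, mild enough to spare the aryl TIPS ether and the 2,2-dimethylchromene; the aldehyde is used at once to avoid self-aldol condensation.

Step 6
Reactants: 8 2-Ar-acetaldehyde
Product: 9 2-Ar-prop-2-enal
Conditions: 37% aq. HCHO, pyrrolidine (10 mol %), EtCO2H (10 mol %), i-PrOH, 45 °C
Reagents that add atoms: formaldehyde, C=O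
Why: Amine-salt-catalysed Mannich condensation and elimination (α-methylenation of an aldehyde), a standard entry to 2-arylacroleins; the product is kept cold in solution and used directly because such enals dimerise on standing.

Step 7
Reactants: 9 2-Ar-prop-2-enal; 10 phloroglucinol (benzene-1,3,5-triol)
Product: 12 (3R)-3-Ar-chromane-2,5,7-triol (lactol; C2 epimers), via open-chain aldehyde 11 (not isolated)
Conditions: 10 (4 equiv), (S)-N1,N1-diethyl-3,3-dimethylbutane-1,2-diamine·TfOH (20 mol %), MeCN–THF, −20 °C
Reagents that add atoms: none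
Why: Proposed new method: the primary amine of the catalyst condenses with enal 9 to an α-aryl iminium ion, a ring carbon of 10 adds to its unsubstituted CH2 terminus (C4–C4a) and rearomatises, the resulting enamine is protonated at C3 by the adjacent trialkylammonium arm of the catalyst, and hydrolysis (aldehyde 11) is followed by attack of a flanking phenol on the carbonyl carbon (O1–C2). The closest known reaction type is the primary amine–TfOH catalysed Friedel–Crafts addition of indoles to α-substituted acroleins with enantioselective enamine protonation, taken together with amine-catalysed phenol–enal [3+3] annulations to chroman-2-ols; a polyphenol with an α-arylacrolein has not been run this way. Ring C closes by reversible 6-exo-trig addition of the phenolic oxygen to the aldehyde (or its iminium ion) to give the hemiacetal. C3 is set by catalyst control, through intramolecular delivery of the proton from the ammonium N–H to one face of the enamine carbon, whereas C2 is a freely equilibrating hemiacetal centre that is removed later. The step needs C-attack at a single site, one alkylation only and survival of the C3 configuration: the threefold symmetry of 10 makes all ring carbons and both flanking hydroxyls equivalent, the fourfold excess of 10 should suppress a second alkylation, and the lactol keeps the α-aryl aldehyde masked from enamine formation and enolisation.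

Step 8
Reactants: 12 (3R)-3-Ar-chromane-2,5,7-triol
Product: 13 2-[(2R)-3-hydroxy-2-Ar-propyl]benzene-1,3,5-triol
Conditions: NaBH4, MeOH–THF, −20 °C → 0 °C
Reagents that add atoms: none
Why: Borohydride reduction of a lactol, which reacts through the small equilibrium share of its ring-opened hydroxy-aldehyde tautomer (the open-chain form 11 of step 7), so that the carbonyl is reduced as fast as it is unmasked and C3 should not epimerise; an ionic silane/Lewis acid reduction is avoided because its oxocarbenium ion next to C3–H could eliminate and because acid with a hydride donor could saturate the chromene.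

Step 9
Reactants: 13 2-[(2R)-3-hydroxy-2-Ar-propyl]benzene-1,3,5-triol
Product: 14 (3R)-3-Ar-chromane-5,7-diol
Conditions: PPh3, DIAD (betaine preformed), THF (0.02 M), 0 °C
Reagents that add atoms: none
Why: Intramolecular Mitsunobu etherification (6-exo-tet displacement of the activated primary alcohol by an ortho phenol); the two ortho hydroxyls are equivalent, the para hydroxyl cannot reach, and C3 is not a reacting centre, so its configuration is retained.

Step 10
Reactants: 14 (3R)-3-Ar-chromane-5,7-diol
Product: 15 (3R)-3-Ar-7-[(triisopropylsilyl)oxy]chroman-5-ol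
Conditions: TIPSCl (1.0 equiv), imidazole, DMF, −20 °C
Reagents that add atoms: chlorotriisopropylsilane, CC(C)[Si](Cl)(C(C)C)C(C)C
Why: Sterically controlled phenol silylation: O7 has two ortho hydrogens whereas O5 is crowded by the peri C4 methylene, so the bulky chloride should select O7.

Step 11
Reactants: 16 2-methylbut-3-en-2-ol
Product: 18 isobutyl 2-methylbut-3-en-2-yl carbonate, via lithium alkoxide 17 (not isolated)
Conditions: n-BuLi, THF, −78 °C; then i-BuOCOCl, −78 °C → rt
Reagents that add atoms: isobutyl chloroformate, CC(C)COC(=O)Cl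
Why: Acylation of a lithium tertiary alkoxide with a chloroformate, a routine preparation of mixed allylic carbonates.

Step 12
Reactants: 15 (3R)-3-Ar-7-[(triisopropylsilyl)oxy]chroman-5-ol; 18 isobutyl 2-methylbut-3-en-2-yl carbonate
Product: 19 (3R)-5-[(2-methylbut-3-en-2-yl)oxy]-3-Ar-7-[(triisopropylsilyl)oxy]chromane
Conditions: 18 (2 equiv), Pd(PPh3)4 (5 mol %), THF, 0 °C
Reagents that add atoms: none
Why: Tsuji–Trost O-allylation: zerovalent palladium ionises the carbonate, the released isobutoxide deprotonates the phenol, and the phenoxide attacks the more substituted terminus of the 1,1-dimethylallyl complex under kinetic control at 0 °C to give the tertiary ether.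

Step 13
Reactants: 19 (3R)-5-[(2-methylbut-3-en-2-yl)oxy]-3-Ar-7-[(triisopropylsilyl)oxy]chromane
Product: 21 (3R)-6-(3-methylbut-2-en-1-yl)-3-Ar-7-[(triisopropylsilyl)oxy]chroman-5-ol, via cyclohexadienone 20 (not isolated)
Conditions: PhMe, 110–120 °C (sealed tube)
Reagents that add atoms: none
Why: Aromatic Claisen rearrangement: O5 has a single free ortho carbon (C6, since C4a is substituted), so the [3,3] shift delivers the allyl unit with transposition to C6 as a 3-methylbut-2-enyl group, and tautomerisation restores the 5-phenol.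

Step 14
Reactants: 21 (3R)-6-(3-methylbut-2-en-1-yl)-3-Ar-7-[(triisopropylsilyl)oxy]chroman-5-ol
Product: 22 (3R)-5-methoxy-6-(3-methylbut-2-en-1-yl)-3-Ar-7-[(triisopropylsilyl)oxy]chromane
Conditions: MeI, K2CO3, acetone, 45 °C
Reagents that add atoms: iodomethane, CI
Why: Williamson O-methylation of the only free phenol under carbonate conditions that the aryl TIPS ethers should tolerate.

Step 15
Reactants: 22 (3R)-5-methoxy-6-(3-methylbut-2-en-1-yl)-3-Ar-7-[(triisopropylsilyl)oxy]chromane
Product: 23 (3R)-3-(5-hydroxy-2,2-dimethyl-2H-chromen-8-yl)-5-methoxy-6-(3-methylbut-2-en-1-yl)chroman-7-ol (CNP0119857.1)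
Conditions: Bu4NF (2.5 equiv), AcOH (2.5 equiv), THF, 0 °C → rt
Reagents that add atoms: none
Why: Fluoride cleavage of both aryl silyl ethers, buffered with acetic acid so that the ortho-prenyl phenol is exposed neither to strong base nor to acid that could cyclise it onto the prenyl group.

**Compound list**

1 | 2,4-dihydroxybenzaldehyde | O=Cc1ccc(O)cc1O | starting material
2 | 2-hydroxy-4-[(triisopropylsilyl)oxy]benzaldehyde | O=Cc1ccc(O[Si](C(C)C)(C(C)C)C(C)C)cc1O | intermediate
3 | 3-chloro-3-methylbut-1-yne | CC(C)(Cl)C#C | starting material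
4 | 2-[(2-methylbut-3-yn-2-yl)oxy]-4-[(triisopropylsilyl)oxy]benzaldehyde | O=Cc1ccc(O[Si](C(C)C)(C(C)C)C(C)C)cc1OC(C)(C)C#C | intermediate
5 | 2-hydroxy-3-(3-methylbuta-1,2-dien-1-yl)-4-[(triisopropylsilyl)oxy]benzaldehyde (not isolated) | O=Cc1ccc(O[Si](C(C)C)(C(C)C)C(C)C)c(C=C=C(C)C)c1O | intermediate
6 | 2,2-dimethyl-5-[(triisopropylsilyl)oxy]-2H-chromene-8-carbaldehyde | O=Cc1ccc(O[Si](C(C)C)(C(C)C)C(C)C)c2c1OC(C)(C)C=C2 | intermediate
7 | 8-(2-methoxyethenyl)-2,2-dimethyl-5-[(triisopropylsilyl)oxy]-2H-chromene (E/Z mixture) | COC=Cc1ccc(O[Si](C(C)C)(C(C)C)C(C)C)c2c1OC(C)(C)C=C2 | intermediate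
8 | 2-{2,2-dimethyl-5-[(triisopropylsilyl)oxy]-2H-chromen-8-yl}acetaldehyde | O=CCc1ccc(O[Si](C(C)C)(C(C)C)C(C)C)c2c1OC(C)(C)C=C2 | intermediate
9 | 2-{2,2-dimethyl-5-[(triisopropylsilyl)oxy]-2H-chromen-8-yl}prop-2-enal | O=CC(=C)c1ccc(O[Si](C(C)C)(C(C)C)C(C)C)c2c1OC(C)(C)C=C2 | intermediate
10 | phloroglucinol (benzene-1,3,5-triol) | Oc1cc(O)cc(O)c1 | starting material
11 | (2R)-2-Ar-3-(2,4,6-trihydroxyphenyl)propanal (not isolated) | Oc1cc(O)cc(O)c1C[C@H](c1ccc(O[Si](C(C)C)(C(C)C)C(C)C)c2c1OC(C)(C)C=C2)C=O | intermediate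
12 | (3R)-3-Ar-chromane-2,5,7-triol (C2 epimers) | Oc1cc(O)cc2c1C[C@H](c1ccc(O[Si](C(C)C)(C(C)C)C(C)C)c3c1OC(C)(C)C=C3)C(O)O2 | intermediate
13 | 2-[(2R)-3-hydroxy-2-Ar-propyl]benzene-1,3,5-triol | Oc1cc(O)cc(O)c1C[C@H](c1ccc(O[Si](C(C)C)(C(C)C)C(C)C)c2c1OC(C)(C)C=C2)CO | intermediate
14 | (3R)-3-Ar-chromane-5,7-diol | Oc1cc(O)cc2c1C[C@H](c1ccc(O[Si](C(C)C)(C(C)C)C(C)C)c3c1OC(C)(C)C=C3)CO2 | intermediate
15 | (3R)-3-Ar-7-[(triisopropylsilyl)oxy]chroman-5-ol | Oc1cc(O[Si](C(C)C)(C(C)C)C(C)C)cc2c1C[C@H](c1ccc(O[Si](C(C)C)(C(C)C)C(C)C)c3c1OC(C)(C)C=C3)CO2 | intermediate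
16 | 2-methylbut-3-en-2-ol | CC(C)(O)C=C | starting material
17 | lithium 2-methylbut-3-en-2-olate (not isolated) | [Li+].[O-]C(C)(C)C=C | intermediate
18 | isobutyl 2-methylbut-3-en-2-yl carbonate | CC(C)COC(=O)OC(C)(C)C=C | intermediate
19 | (3R)-5-[(2-methylbut-3-en-2-yl)oxy]-3-Ar-7-[(triisopropylsilyl)oxy]chromane | C=CC(C)(C)Oc1cc(O[Si](C(C)C)(C(C)C)C(C)C)cc2c1C[C@H](c1ccc(O[Si](C(C)C)(C(C)C)C(C)C)c3c1OC(C)(C)C=C3)CO2 | intermediate
20 | (3R)-6-(3-methylbut-2-en-1-yl)-3-Ar-7-[(triisopropylsilyl)oxy]-3,4-dihydro-2H-chromen-5(6H)-one (not isolated; C6 unassigned) | O=C1C(CC=C(C)C)C(O[Si](C(C)C)(C(C)C)C(C)C)=CC2=C1C[C@H](c1ccc(O[Si](C(C)C)(C(C)C)C(C)C)c3c1OC(C)(C)C=C3)CO2 | intermediate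
21 | (3R)-6-(3-methylbut-2-en-1-yl)-3-Ar-7-[(triisopropylsilyl)oxy]chroman-5-ol | Oc1c(CC=C(C)C)c(O[Si](C(C)C)(C(C)C)C(C)C)cc2c1C[C@H](c1ccc(O[Si](C(C)C)(C(C)C)C(C)C)c3c1OC(C)(C)C=C3)CO2 | intermediate
22 | (3R)-5-methoxy-6-(3-methylbut-2-en-1-yl)-3-Ar-7-[(triisopropylsilyl)oxy]chromane | COc1c(CC=C(C)C)c(O[Si](C(C)C)(C(C)C)C(C)C)cc2c1C[C@H](c1ccc(O[Si](C(C)C)(C(C)C)C(C)C)c3c1OC(C)(C)C=C3)CO2 | intermediate
23 | (3R)-3-(5-hydroxy-2,2-dimethyl-2H-chromen-8-yl)-5-methoxy-6-(3-methylbut-2-en-1-yl)chroman-7-ol | COc1c(CC=C(C)C)c(O)cc2c1C[C@H](c1ccc(O)c3c1OC(C)(C)C=C3)CO2 | target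

**Step count**

Total: 15 steps. Longest linear sequence: 14 steps (steps 1–10 and 12–15, from 2,4-dihydroxybenzaldehyde); step 11 prepares the carbonate.

**Steps most likely to fail**

1. Step 7 (the step labelled as a proposed new method). The enamine may be protonated with poor facial control, because the strongly nucleophilic triol can also add by an uncatalysed or simply acid-catalysed pathway and because the product aldehyde can re-enter the enamine manifold before the lactol closes. Oligomerisation of 9 and a second alkylation would drain material further. The fallback is an Evans alkylation (known chemistry), setting out from aldehyde 8 and returning at 13. Pinnick oxidation of 8 (NaClO2, NaH2PO4, 2-methylbut-2-ene, t-BuOH–H2O) should give the arylacetic acid F1. Pivaloyl chloride and Et3N in THF convert it into the mixed pivalic anhydride F2, which acylates commercial (R)-4-benzyloxazolidin-2-one in the presence of LiCl to give the imide F3. Separately, commercial 2-methylbenzene-1,3,5-triol is acylated (PivCl, pyridine) to the tripivalate F4 and brominated at the benzylic carbon (NBS, AIBN, PhCF3, 80 °C) to the benzyl bromide F5, whose acyloxy groups keep it from ionising. NaN(SiMe3)2 (THF, −78 °C) turns F3 into the chelated Z sodium enolate F6, which is alkylated by F5 on the face opposite the benzyl group of the auxiliary to give the alkylated imide F7; for an arylacetyl imide the (R)-auxiliary leads to the (R)-centre. LiAlH4 (THF, 0 °C) then removes the auxiliary reductively and cleaves the three pivalates to give 13, from which steps 9–15 follow unchanged.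

2. Step 10. The silyl chloride may not distinguish the two phenols well enough, so that silylation at O5 and double silylation accompany the 7-O-ether. The fallback, from 14 back to 15, hands the discrimination to an enzyme working in the deprotection direction. Acetylation of 14 (Ac2O, pyridine) gives the diacetate F8. Lipase-catalysed alcoholysis of polyphenol acetates is a known regioselective method that removes the most exposed ester, so Pseudomonas cepacia lipase with n-BuOH in THF at 40 °C should cleave the 7-acetate and leave the 5-monoacetate F9. Silylation of its single free phenol (TIPSCl, imidazole, DMF) gives the silyl ether F10, and ammonolysis of the aryl acetate (NH3, MeOH, 0 °C) returns 15.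

3. Step 13. Thermal fragmentation of the tertiary allyl ether (loss of isoprene back to 15) may outrun the sigmatropic shift into C6, which lies between two oxygen substituents, one of them a bulky silyl ether. The fallback goes from 15 directly to 21 and bypasses steps 12 and 13. NaH in toluene at rt converts 15 into the sodium phenoxide F11, which is C-alkylated with 1-bromo-3-methylbut-2-ene. In a non-polar solvent the contact ion pair directs the allyl halide to the ortho carbon, and C6 is the only free ortho carbon of O5, so the dienone 20 and then, by tautomerisation, 21 should result after separation from any O-prenyl ether.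

**Further compounds**

F1 | step 7 | 2-{2,2-dimethyl-5-[(triisopropylsilyl)oxy]-2H-chromen-8-yl}acetic acid | OC(=O)Cc1ccc(O[Si](C(C)C)(C(C)C)C(C)C)c2c1OC(C)(C)C=C2
F2 | step 7 | 2-Ar-acetic 2,2-dimethylpropanoic anhydride (not isolated) | CC(C)(C)C(=O)OC(=O)Cc1ccc(O[Si](C(C)C)(C(C)C)C(C)C)c2c1OC(C)(C)C=C2
F3 | step 7 | (4R)-4-benzyl-3-(2-Ar-acetyl)oxazolidin-2-one | O=C(Cc1ccc(O[Si](C(C)C)(C(C)C)C(C)C)c2c1OC(C)(C)C=C2)N1[C@H](Cc2ccccc2)COC1=O
F4 | step 7 | 2-methylbenzene-1,3,5-triyl tris(2,2-dimethylpropanoate) | Cc1c(OC(=O)C(C)(C)C)cc(OC(=O)C(C)(C)C)cc1OC(=O)C(C)(C)C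
F5 | step 7 | 2-(bromomethyl)benzene-1,3,5-triyl tris(2,2-dimethylpropanoate) | BrCc1c(OC(=O)C(C)(C)C)cc(OC(=O)C(C)(C)C)cc1OC(=O)C(C)(C)C
F6 | step 7 | sodium (Z)-enolate of (4R)-4-benzyl-3-(2-Ar-acetyl)oxazolidin-2-one (not isolated) | [Na+].[O-]/C(=C\c1ccc(O[Si](C(C)C)(C(C)C)C(C)C)c2c1OC(C)(C)C=C2)N1[C@H](Cc2ccccc2)COC1=O
F7 | step 7 | (4R)-4-benzyl-3-{(2R)-2-Ar-3-[2,4,6-tris(2,2-dimethylpropanoyloxy)phenyl]propanoyl}oxazolidin-2-one | CC(C)(C)C(=O)Oc1cc(OC(=O)C(C)(C)C)cc(OC(=O)C(C)(C)C)c1C[C@H](c1ccc(O[Si](C(C)C)(C(C)C)C(C)C)c2c1OC(C)(C)C=C2)C(=O)N1[C@H](Cc2ccccc2)COC1=O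
F8 | step 10 | (3R)-3-Ar-chromane-5,7-diyl diacetate | CC(=O)Oc1cc(OC(C)=O)cc2c1C[C@H](c1ccc(O[Si](C(C)C)(C(C)C)C(C)C)c3c1OC(C)(C)C=C3)CO2
F9 | step 10 | (3R)-3-Ar-7-hydroxychroman-5-yl acetate | CC(=O)Oc1cc(O)cc2c1C[C@H](c1ccc(O[Si](C(C)C)(C(C)C)C(C)C)c3c1OC(C)(C)C=C3)CO2
F10 | step 10 | (3R)-3-Ar-7-[(triisopropylsilyl)oxy]chroman-5-yl acetate | CC(=O)Oc1cc(O[Si](C(C)C)(C(C)C)C(C)C)cc2c1C[C@H](c1ccc(O[Si](C(C)C)(C(C)C)C(C)C)c3c1OC(C)(C)C=C3)CO2
F11 | step 13 | sodium (3R)-3-Ar-7-[(triisopropylsilyl)oxy]chroman-5-olate (not isolated) | [Na+].[O-]c1cc(O[Si](C(C)C)(C(C)C)C(C)C)cc2c1C[C@H](c1ccc(O[Si](C(C)C)(C(C)C)C(C)C)c3c1OC(C)(C)C=C3)CO2
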